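Amounts first. Ochre, green, amber, grey and red each get 0.20 M of Q and 1.20 equiv of E, so Q is your limiting reagent. Here is what you have.

| flask | Q | E | remark | time |
|---|---|---|---|---|
| maple | 0.20 M | 1.2 equiv | run made earlier |  |
| cedar | 0.20 M | 0.80 equiv | run made earlier |  |
| elm | 0.20 M | 1.8 equiv | run made earlier |  |
| ash | 0.40 M | 1.2 equiv | run made earlier |  |
| ochre | 0.20 M (in portions, 4, over 3.0 d) | 1.20 equiv | first portion at the start, last at 3.0 d | 8.0 d |
| green | 0.20 M | 1.20 equiv | everything together at the start | 8.0 d |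
| amber | 0.20 M | 1.20 equiv (fed, over 3.0 d) | all else is in the flask from the start; the feed brings no volume worth counting | 8.0 d |
| grey | 0.20 M | 1.20 equiv (fed, over 8.0 h) | all else is in the flask from the start; the feed brings no volume worth counting | 8.0 d |
| red | 0.20 M (fed, over 3.0 d) | 1.20 equiv | all else is in the flask from the start; the feed brings no volume worth counting | 8.0 d |

| run | time / d | Z / % | Q / % |
|---|---|---|---|
| maple | 1.25 | 25.9 | 0 |
| maple | 2.50 | 25.4 | 0 |
| maple | 4.00 | 25.4 | 1.0 |
| maple | 5.00 | 25.1 | 0 |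
| maple | 6.00 | 25.4 | 0.2 |
| maple | 8.00 | 25.1 | 0.4 |
| cedar | 0.833 | 20.5 | 20.5 |
| cedar | 1.67 | 19.8 | 20.1 |
| cedar | 2.50 | 20.3 | 19.6 |
| cedar | 3.00 | 19.5 | 19.8 |
| cedar | 4.00 | 19.4 | 20.2 |
| cedar | 5.00 | 19.8 | 20.0 |
| elm | 0.417 | 27.6 | 0.8 |
| elm | 0.625 | 26.1 | 0.5 |
| elm | 1.04 | 24.9 | 0 |
| elm | 1.67 | 25.2 | 0 |
| elm | 3.00 | 25.2 | 0.7 |
| elm | 5.00 | 26.1 | 0 |
| ash | 0.417 | 27.0 | 0 |
| ash | 0.833 | 26.1 | 0.9 |
| ash | 1.25 | 25.6 | 0 |
| ash | 2.50 | 25.6 | 0 |
| ash | 5.00 | 25.8 | 0.6 |

(scatter of a reading: 0.5 percentage points)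



* the flask that comes out highest in amount of Z, in percent of the Q charged, or "all alike" when all lie within 1.5 percentage points (ochre / green / amber / grey / red / all alike)
* Z at the end, in percent of the Q charged, ochre
* Z at the end, in percent of the Q charged, green
* Z at the end, in percent of the Q charged, amber
* Z at the end, in percent of the Q charged, grey
* Z at the end, in percent of the Q charged, red

Carry one number: the Z share, the Z standing at the end per Q used. Cedar gives it. With 0.80 equiv of E it stops at 20.0% Q, so one E goes with one Q.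

Z share = 19.8% / 0.80 equiv = 24.8%

Z at the end = Z share × Q used

Q used = the smaller of Q charged and E charged

Maple is a separate reading and stands at 25.1% with Q used up. Elm has more E and reads 26.1%. Ash has twice the Q and reads 25.8%. Neither moves the share beyond a point or so.

When you come back, expect Q near zero and Z at 24.8% in each flask. Don't cut E. Cedar, with 0.80 equiv of E, reads 19.8% Z, and maple, with 1.2 equiv, reads 25.1%. Leave the feeds alone. Ochre, amber and red finish at 3.0 d, and elm's Z came down from 27.6% to 24.9% by 1.04 d. The 5.00 d left after the feeds is longer than that.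

The forecast, a little above my figure, puts each flask at 25.3% and answers all alike: “The runs suggest that dosing will not matter.”

The flasks give ochre 25.2%, green 25.2%, amber 25.2%, grey 25.2% and red 25.2%, so the answer is all alike. That is 0.40 percentage points above my Z share, and a single reading scatters by 0.5 points.

    Q + E → L (k = 3.60 L mol⁻¹ h⁻¹)
    Z ⇌ D (K = 0.550, k = 0.0630 h⁻¹)
    Q + E → G (k = 1.70 L mol⁻¹ h⁻¹)
    Q → J (k = 4.70 × 10⁻⁵ h⁻¹)
    Q + E → Z (k = 3.40 L mol⁻¹ h⁻¹)

In ochre, Z and D relax with a half-life of 0.163 d, shorter than the 8.0 d of the run. J, made from Q without E, stands at 0.149% in amber.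

Take the neighbour of ochre with 0.720 equiv of E. The Z share gives 17.9%. Computed, it ends at 18.2% Z, with E at 0% and Q at 27.8%.

(The runs are calculated on assumed constants, and the scatter is random.)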